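**Retrosynthetic overview**
The strategy rests on ring B (C5–C10): oxygen on C6, the quaternary C10, and two vicinal one-carbon branches of different oxidation level, C17 on C8 (aldehyde level) and C11 on C9 (acid level).
Ring B is disconnected by a [4+2] at C7–C8 and C9–C10 into a 2-silyloxy diene (C10, C5, C6, C7, with ring A from β-cyclocitral) and an enantiopure 5-menthyloxybutenolide (C9, C8; lactone C=O = C11, acetal carbon = C17).
After the cycloaddition: trans-decalone, thermodynamic reduction to the equatorial C6 alcohol, lactone opening with release of menthol, and C9 epimerisation at the C11 aldehyde stage.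
The side chain is disconnected at C12–C13: C9-vinyl (C11=C12) by hydroboration and B-alkyl Suzuki coupling with a (Z)-β-iodoenoate (C13–C16); C7=C8 comes last from the saturated C17 aldehyde, then formate and desilylation.
Ring order: ring A is bought, ring B is closed in the key step, the lactone ring is temporary.

Key step: step 6

Remark: labdane numbering is used (decalin C1–C10, C17 on C8, side chain C11–C16 on C9). In the target H-5 and the C6 hydroxyl are trans to the C10 methyl, the C9 side chain is cis to it, and C12 is cis to the ester across C13=C14 (2E).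

**Route**

Step 1
Reactants: 1 β-cyclocitral
Product: 2 1-(2,6,6-trimethylcyclohex-1-en-1-yl)ethan-1-ol (racemic)
Conditions: MeMgBr, THF, 0 °C; aq. NH4Cl
Reagents that add atoms: methylmagnesium bromide, C[Mg]Br
Why: Grignard 1,2-addition to the hindered enal; the carbinol centre is racemic and is destroyed in step 2.

Step 2
Reactants: 2 1-(2,6,6-trimethylcyclohex-1-en-1-yl)ethan-1-ol
Product: 3 1-(2,6,6-trimethylcyclohex-1-en-1-yl)ethan-1-one
Conditions: Dess–Martin periodinane, CH2Cl2, rt
Reagents that add atoms: none
Why: Dess–Martin oxidation of the allylic secondary alcohol, free of acid or base that could move the ring double bond.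

Step 3
Reactants: 3 1-(2,6,6-trimethylcyclohex-1-en-1-yl)ethan-1-one
Product: 5 1-[1-(tert-butyldimethylsilyloxy)ethenyl]-2,6,6-trimethylcyclohex-1-ene, via lithium enolate 4 (not isolated)
Conditions: LDA, THF, −78 °C; TBSCl, DMPU, −78 °C to 0 °C
Reagents that add atoms: tert-butyldimethylsilyl chloride, CC(C)(C)[Si](C)(C)Cl
Why: Kinetic deprotonation of the acetyl methyl and O-silylation (silyl enol ether formation) should give the cross-conjugated 2-silyloxy diene and not the extended dienol ether.

Step 4
Reactants: 6 furfural
Product: 7 5-hydroxyfuran-2(5H)-one (racemic)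
Conditions: O2, rose bengal (cat.), hν, MeOH, rt
Reagents that add atoms: dioxygen, O=O
Why: Dye-sensitised photooxygenation: singlet oxygen adds [4+2] across the furan and methanol cleaves the formyl group as methyl formate; the hemiacetal centre is reset in step 5.

Step 5
Reactants: 7 5-hydroxyfuran-2(5H)-one, 8 (1S,2R,5S)-(+)-menthol
Product: 9 (5S)-5-[(1S,2R,5S)-menthyloxy]furan-2(5H)-one
Conditions: CSA (cat.), toluene, reflux (Dean–Stark); crystallisation from hexane
Reagents that add atoms: none
Why: Acid-catalysed acetalisation gives both C5 epimers, which interconvert through the oxocarbenium ion, so crystallisation of the (5S) epimer (mirror image of the well-known (5R) compound from (−)-menthol) should drain the mixture.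

Step 6
Reactants: 5 1-[1-(tert-butyldimethylsilyloxy)ethenyl]-2,6,6-trimethylcyclohex-1-ene, 9 (5S)-5-[(1S,2R,5S)-menthyloxy]furan-2(5H)-one
Product: 10 endo cycloadduct (C5=C6 silyl enol ether; cis-fused γ-lactone with C11 carbonyl on C9 and the (17S) menthyl acetal carbon C17 on C8, both trans to the C10 methyl)
Conditions: CH2Cl2, BHT (cat.), 1.2 GPa, 45 °C, 72 h; 5 in excess
Reagents that add atoms: none
Why: A concerted but asynchronous normal-electron-demand [4+2] cycloaddition is expected, the closest known reaction type being the thermal Diels–Alder reaction of 2-silyloxybuta-1,3-dienes with 5-alkoxyfuran-2(5H)-ones, here driven by pressure because the diene must reach a twisted s-cis geometry with its C10 methyl pointing inward. The silyloxy group on C6 and the two alkyl groups on C10 make C7 the nucleophilic terminus, so C7 bonds to the β-carbon of the butenolide (C8) and C10 closes onto the α-carbon (C9), which places the lactone carbonyl at C11 and the acetal carbon at C17. Ring B (C5–C10) is closed by the cycloaddition itself, both σ-bonds forming suprafacially on each partner, so H-8 and H-9 are cis and the lactone is cis-fused. C8 and C9 are set by approach to the butenolide face anti to the menthyloxy group, that is by the C17 acetal centre, and C10 by the endo orientation (diene carbons C5 and C6 over the lactone carbonyl) on that face, which puts the C10 methyl trans to C11 and gives the C10 configuration of the target. The step needs regio-, facial and endo selectivity: the donor pattern of the diene secures the first, the menthyloxy group the second, and secondary overlap the third, which is the least certain; an exo adduct is a diastereomer while the auxiliary is attached and has to be removed by chromatography here, since it would lead to the enantiomeric decalin later. High pressure favours the compact transition state and allows a temperature at which the silyl enol ether survives.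

Step 7
Reactants: 10 endo cycloadduct
Product: 11 keto lactone (C6 ketone; H-5 trans to the C10 methyl; menthyloxy lactone unchanged)
Conditions: aq. HF, MeCN, 0 °C
Reagents that add atoms: none
Why: Protodesilylation of the silyl enol ether with protonation of C5 on the face opposite the adjacent axial C10 methyl, which is also the thermodynamically preferred trans ring fusion.

Step 8
Reactants: 11 keto lactone
Product: 12 hydroxy lactone (equatorial C6 hydroxyl, trans to the C10 methyl and cis to H-5)
Conditions: SmI2, THF/H2O, 0 °C to rt
Reagents that add atoms: none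
Why: Single-electron (dissolving-metal type) ketone reduction, in which the ketyl/carbanion places the bulky oxygen–samarium group equatorial before protonation at carbon, so the more stable equatorial alcohol is expected where hydride would attack anti to the axial C4 and C10 methyls and give the axial epimer; the five-membered lactone should be inert to this reagent.

Step 9
Reactants: 12 hydroxy lactone
Product: 13 C6 tert-butyldimethylsilyl ether of 12
Conditions: TBSOTf, 2,6-lutidine, CH2Cl2, 0 °C to rt
Reagents that add atoms: tert-butyldimethylsilyl triflate, CC(C)(C)[Si](C)(C)OS(=O)(=O)C(F)(F)F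
Why: Silylation with the triflate, chosen because the equatorial C6 hydroxyl is peri to the equatorial C4 methyl and hindered.

Step 10
Reactants: 13 silyl ether lactone
Product: 14 ester aldehyde (C11 methyl ester on C9, still trans to the C10 methyl and axial; C17 aldehyde on C8, equatorial; 6-OTBS)
Conditions: NaOMe (cat.), MeOH, 0 °C to rt
Reagents that add atoms: methanol, CO
Why: Methoxide-catalysed transesterification opens the lactone and the freed hemiacetal alkoxide expels menthoxide (pseudo-ester to normal ester conversion), which recovers the auxiliary; any C9 epimerisation here only anticipates step 13.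

Step 11
Reactants: 14 ester aldehyde
Product: 15 C17 dimethyl acetal of 14
Conditions: HC(OMe)3, PPTS (cat.), MeOH, rt
Reagents that add atoms: trimethyl orthoformate, COC(OC)OC; methanol, CO
Why: Acid-catalysed acetalisation masks C17 so that C11 can be reduced, oxidised and olefinated.

Step 12
Reactants: 15 ester acetal
Product: 16 C11 primary alcohol (C17 dimethyl acetal; 6-OTBS)
Conditions: LiAlH4, THF, 0 °C to rt
Reagents that add atoms: none
Why: LiAlH4 ester reduction; acetal and silyl ether are inert.

Step 13
Reactants: 16 C11 primary alcohol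
Product: 18 equatorial C11 aldehyde (C11 cis to the C10 methyl; C17 dimethyl acetal; 6-OTBS), via axial C11 aldehyde 17 (not isolated)
Conditions: Dess–Martin periodinane, pyridine, CH2Cl2, 0 °C; aqueous work-up; then DBU (cat.), CH2Cl2, rt
Reagents that add atoms: none
Why: Buffered Dess–Martin oxidation (no acid that could close a cyclic acetal onto C17) followed by base epimerisation through the enolate, which should set C9 under thermodynamic control with C11 equatorial and trans to the C8 substituent.

Step 14
Reactants: 18 equatorial C11 aldehyde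
Product: 19 C9 vinyl compound (C11=C12; C17 dimethyl acetal; 6-OTBS)
Conditions: Ph3PCH3Br, KHMDS, THF, 0 °C to rt
Reagents that add atoms: methyltriphenylphosphonium bromide, C[P+](c1ccccc1)(c1ccccc1)c1ccccc1.[Br-]
Why: Wittig methylenation of an aldehyde that already sits in its stable configuration, so the basic ylide cannot erode C9.

Step 15
Reactants: 20 methyl 4-hydroxybut-2-ynoate
Product: 21 methyl (2Z)-4-hydroxy-3-iodobut-2-enoate
Conditions: NaI, AcOH, MeCN, 80 °C
Reagents that add atoms: sodium iodide, [Na+].[I-]
Why: Hydroiodination of the ynoate by conjugate addition of iodide and anti protonation gives the (Z)-β-iodoenoate, with iodine cis to the ester and the hydroxymethyl group trans, so lactonisation is not possible.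

Step 16
Reactants: 19 C9 vinyl compound, 21 methyl (2Z)-4-hydroxy-3-iodobut-2-enoate
Product: 23 coupled (2E)-enoate (C16 hydroxyl; C17 dimethyl acetal; 6-OTBS), via B-alkyl-9-BBN 22 (not isolated)
Conditions: 9-BBN, THF, 0 °C to rt; then 21, Pd(dppf)Cl2 (cat.), AsPh3 (cat.), Cs2CO3, DMF/H2O, rt
Reagents that add atoms: none
Why: Anti-Markovnikov hydroboration of the only alkene followed by B-alkyl Suzuki–Miyaura coupling, which proceeds with retention at the vinyl iodide and so fixes C12 cis to the ester.

Step 17
Reactants: 23 coupled (2E)-enoate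
Product: 24 saturated C17 aldehyde (formyl group equatorial on C8; 6-OTBS; C16 hydroxyl)
Conditions: PPTS (cat.), acetone/H2O, 45 °C
Reagents that add atoms: water, O
Why: Mild acid hydrolysis of the dimethyl acetal, under which the hindered secondary silyl ether and the enoate should survive.

Step 18
Reactants: 24 saturated C17 aldehyde
Product: 25 C8 phenylselenide of 24 (selenium expected trans to the C10 methyl)
Conditions: N-(phenylseleno)phthalimide, pyrrolidine (cat.), CH2Cl2, rt
Reagents that add atoms: N-(phenylseleno)phthalimide, O=C1c2ccccc2C(=O)N1[Se]c1ccccc1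
Why: Amine-catalysed α-selenenylation through the C8=C17 enamine; the new C8 centre is removed in step 19, so its configuration is not critical.

Step 19
Reactants: 25 C8 phenylselenide
Product: 27 enal (C7=C8 conjugated to the C17 aldehyde; 6-OTBS; C16 hydroxyl), via selenoxide 26 (not isolated)
Conditions: mCPBA, CH2Cl2, −78 °C; then pyridine, −78 °C to rt
Reagents that add atoms: none
Why: Selenoxide syn-elimination, expected to remove the secondary C7–H and give the trisubstituted alkene in preference to the tertiary C9–H next to the quaternary C10, which would give a strained tetrasubstituted alkene.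

Step 20
Reactants: 27 enal
Product: 28 C16 formate of 27
Conditions: HCO2H, DCC, DMAP (cat.), CH2Cl2, 0 °C
Reagents that add atoms: formic acid, O=CO
Why: Carbodiimide-mediated (Steglich) formylation of the only free hydroxyl, a primary allylic one.

Step 21
Reactants: 28 C16 formate
Product: 29 target, methyl (2E)-3-[(formyloxy)methyl]-5-(decalinyl)pent-2-enoate with 6-hydroxy, 7-ene and 17-al (CNP0134813.1)
Conditions: HF·pyridine, pyridine, THF, 0 °C to rt
Reagents that add atoms: none
Why: Fluoride-mediated desilylation under buffered, non-nucleophilic acidic conditions, which should spare the formate, the methyl ester and the γ-hydroxy enal.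

**Compound list**
1 | β-cyclocitral | CC1=C(C=O)C(C)(C)CCC1 | starting material
2 | 1-(2,6,6-trimethylcyclohex-1-en-1-yl)ethan-1-ol (racemic) | CC(O)C1=C(C)CCCC1(C)C | intermediate
3 | 1-(2,6,6-trimethylcyclohex-1-en-1-yl)ethan-1-one | CC(=O)C1=C(C)CCCC1(C)C | intermediate
4 | lithium 1-(2,6,6-trimethylcyclohex-1-en-1-yl)ethen-1-olate | [Li]OC(=C)C1=C(C)CCCC1(C)C | intermediate
5 | 1-[1-(tert-butyldimethylsilyloxy)ethenyl]-2,6,6-trimethylcyclohex-1-ene | C=C(O[Si](C)(C)C(C)(C)C)C1=C(C)CCCC1(C)C | intermediate
6 | furfural | O=Cc1ccco1 | starting material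
7 | 5-hydroxyfuran-2(5H)-one (racemic) | OC1OC(=O)C=C1 | intermediate
8 | (1S,2R,5S)-(+)-menthol | C[C@H]1CC[C@@H]([C@H](C1)O)C(C)C | starting material
9 | (5S)-5-[(1S,2R,5S)-menthyloxy]furan-2(5H)-one | O=C1C=C[C@@H](O[C@H]2C[C@@H](C)CC[C@@H]2C(C)C)O1 | intermediate
10 | endo cycloadduct, C5=C6 silyl enol ether, cis-fused (17S)-menthyloxy lactone on C8/C9 trans to the C10 methyl | O=C1O[C@H](O[C@H]4C[C@@H](C)CC[C@@H]4C(C)C)[C@H]2CC(O[Si](C)(C)C(C)(C)C)=C3C(C)(C)CCC[C@@]3(C)[C@@H]12 | intermediate
11 | trans-fused C6 keto lactone | O=C1O[C@H](O[C@H]4C[C@@H](C)CC[C@@H]4C(C)C)[C@H]2CC(=O)[C@@H]3C(C)(C)CCC[C@@]3(C)[C@@H]12 | intermediate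
12 | hydroxy lactone, equatorial 6-OH | O=C1O[C@H](O[C@H]4C[C@@H](C)CC[C@@H]4C(C)C)[C@H]2C[C@@H](O)[C@@H]3C(C)(C)CCC[C@@]3(C)[C@@H]12 | intermediate
13 | 6-OTBS lactone | O=C1O[C@H](O[C@H]4C[C@@H](C)CC[C@@H]4C(C)C)[C@H]2C[C@@H](O[Si](C)(C)C(C)(C)C)[C@@H]3C(C)(C)CCC[C@@]3(C)[C@@H]12 | intermediate
14 | C11 methyl ester (axial on C9), C17 aldehyde (equatorial on C8), 6-OTBS | COC(=O)[C@H]1[C@@H](C=O)C[C@@H](O[Si](C)(C)C(C)(C)C)[C@@H]2C(C)(C)CCC[C@@]12C | intermediate
15 | C17 dimethyl acetal of 14 | COC(=O)[C@H]1[C@@H](C(OC)OC)C[C@@H](O[Si](C)(C)C(C)(C)C)[C@@H]2C(C)(C)CCC[C@@]12C | intermediate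
16 | C11 primary alcohol | OC[C@H]1[C@@H](C(OC)OC)C[C@@H](O[Si](C)(C)C(C)(C)C)[C@@H]2C(C)(C)CCC[C@@]12C | intermediate
17 | axial C11 aldehyde | O=C[C@H]1[C@@H](C(OC)OC)C[C@@H](O[Si](C)(C)C(C)(C)C)[C@@H]2C(C)(C)CCC[C@@]12C | intermediate
18 | equatorial C11 aldehyde (C11 cis to the C10 methyl) | O=C[C@@H]1[C@@H](C(OC)OC)C[C@@H](O[Si](C)(C)C(C)(C)C)[C@@H]2C(C)(C)CCC[C@@]12C | intermediate
19 | C9 vinyl compound | C=C[C@@H]1[C@@H](C(OC)OC)C[C@@H](O[Si](C)(C)C(C)(C)C)[C@@H]2C(C)(C)CCC[C@@]12C | intermediate
20 | methyl 4-hydroxybut-2-ynoate | COC(=O)C#CCO | starting material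
21 | methyl (2Z)-4-hydroxy-3-iodobut-2-enoate | COC(=O)/C=C(\I)CO | intermediate
22 | B-alkyl-9-BBN (boron on C12) | C(C[C@@H]1[C@@H](C(OC)OC)C[C@@H](O[Si](C)(C)C(C)(C)C)[C@@H]2C(C)(C)CCC[C@@]12C)B1C2CCCC1CCC2 | intermediate
23 | coupled (2E)-enoate, C16 OH, C17 dimethyl acetal, 6-OTBS | COC(=O)/C=C(\CC[C@@H]1[C@@H](C(OC)OC)C[C@@H](O[Si](C)(C)C(C)(C)C)[C@@H]2C(C)(C)CCC[C@@]12C)CO | intermediate
24 | saturated C17 aldehyde | COC(=O)/C=C(\CC[C@@H]1[C@@H](C=O)C[C@@H](O[Si](C)(C)C(C)(C)C)[C@@H]2C(C)(C)CCC[C@@]12C)CO | intermediate
25 | C8 phenylselenide (Se trans to the C10 methyl) | COC(=O)/C=C(\CC[C@@H]1[C@@](C=O)([Se]c3ccccc3)C[C@@H](O[Si](C)(C)C(C)(C)C)[C@@H]2C(C)(C)CCC[C@@]12C)CO | intermediate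
26 | C8 phenylselenoxide | COC(=O)/C=C(\CC[C@@H]1[C@@](C=O)([Se](=O)c3ccccc3)C[C@@H](O[Si](C)(C)C(C)(C)C)[C@@H]2C(C)(C)CCC[C@@]12C)CO | intermediate
27 | 7-en-17-al, 6-OTBS, C16 OH | COC(=O)/C=C(\CC[C@@H]1C(C=O)=C[C@@H](O[Si](C)(C)C(C)(C)C)[C@@H]2C(C)(C)CCC[C@@]12C)CO | intermediate
28 | C16 formate, 6-OTBS | COC(=O)/C=C(\CC[C@@H]1C(C=O)=C[C@@H](O[Si](C)(C)C(C)(C)C)[C@@H]2C(C)(C)CCC[C@@]12C)COC=O | intermediate
29 | CNP0134813.1 | COC(=O)/C=C(\CC[C@@H]1C(C=O)=C[C@@H](O)[C@@H]2C(C)(C)CCC[C@@]12C)COC=O | target

**Step count**
Total: 21 steps. Longest linear sequence: 18 steps (1, 2, 3, 6 to 14, 16 to 21).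

**Steps most likely to fail**

Step 6. The cycloaddition may stall because the diene must twist into the s-cis geometry against its inward C10 methyl, and the endo preference may erode, which would feed the enantiomeric decalin series after auxiliary removal. The fallback makes the same two bonds stepwise, as an anionic double Michael sequence instead of a concerted cycloaddition. It sets out from ketone 3 and butenolide 9. Enolate 4 (LDA, THF, −78 °C) is added to 9; conjugate addition of lithium enolates to this butenolide is expected anti to the menthyloxy group and forms C7–C8, giving the enone lactone F1 after quench. F1 is then closed by intramolecular Michael addition of its lactone enolate (C9) to the enone carbon C10 (KOt-Bu, t-BuOH/THF, 0 °C to rt, or as a Mukaiyama–Michael variant through the silyl ketene acetal with TiCl4). The tether imposes the cis lactone fusion, and protonation at C5 returns the route at keto lactone 11; the C10 configuration of this closure would have to be confirmed.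

Step 8. The electron-transfer reduction may be protonated kinetically from the open face and deliver the axial C6 alcohol, or the lactone may take up electrons. The fallback replaces the one-step thermodynamic reduction by hydride reduction and redox epimerisation. It sets out from 11: NaBH4 (MeOH/THF, 0 °C) is expected to give the axial alcohol F2 by attack anti to the axial C4 and C10 methyls. F2 is then equilibrated by reversible hydrogen transfer (Ru(CO)2Cl(η5-C5Ph5) (cat.), KOt-Bu (cat.), toluene, 60 °C), which passes through ketone 11 and lets the more stable equatorial alcohol accumulate, returning at 12.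

Step 19. Syn-elimination of the selenoxide may partly engage the axial C9–H and give the tetrasubstituted C8=C9 enal. The fallback dehydrogenates the preformed C8=C17 enol ether through a palladium enolate (Saegusa–Ito oxidation) instead of eliminating from an sp3 C8–Se centre; it changes the mechanism, but its regiochemistry rests on the same steric preference for the C7 methylene. It sets out from aldehyde 24: TESOTf and Et3N (CH2Cl2, 0 °C) give the bis-silylated enol ether F3 (C17 triethylsilyl enol ether, C16 triethylsilyl ether). Pd(OAc)2 (MeCN, rt) then gives enal F4 by β-hydride elimination toward C7. AcOH/THF/H2O removes the primary triethylsilyl group and returns the route at enal 27.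

**Further compounds**
F1 | step 6 | (5S)-5-menthyloxy-4-[2-oxo-2-(2,6,6-trimethylcyclohex-1-en-1-yl)ethyl]dihydrofuran-2(3H)-one, side chain trans to the menthyloxy group | O=C1C[C@H](CC(=O)C2=C(C)CCCC2(C)C)[C@@H](O[C@H]3C[C@@H](C)CC[C@@H]3C(C)C)O1
F2 | step 8 | hydroxy lactone with axial C6 hydroxyl (C6 epimer of 12) | O=C1O[C@H](O[C@H]4C[C@@H](C)CC[C@@H]4C(C)C)[C@H]2C[C@H](O)[C@@H]3C(C)(C)CCC[C@@]3(C)[C@@H]12
F3 | step 19 | C17 triethylsilyl enol ether of 24 with C16 triethylsilyl ether (enol ether geometry not defined) | COC(=O)/C=C(\CC[C@@H]1C(=CO[Si](CC)(CC)CC)C[C@@H](O[Si](C)(C)C(C)(C)C)[C@@H]2C(C)(C)CCC[C@@]12C)CO[Si](CC)(CC)CC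
F4 | step 19 | C16 triethylsilyl ether of enal 27 | COC(=O)/C=C(\CC[C@@H]1C(C=O)=C[C@@H](O[Si](C)(C)C(C)(C)C)[C@@H]2C(C)(C)CCC[C@@]12C)CO[Si](CC)(CC)CC
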